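Time buys little in this flask at −20 °C: from 12.0 min to 30.0 min the starting material falls from 28% to 24%, while the double product rises from 18% to 23%. So I ask what a further unit of reagent does.

in all of them: starting material 0.80 M; reagent 1.05 equiv; temperature −20 °C
- south-west: the very flask that is asked about, followed so far
- flask: time 30 min

south-west run (percent of the starting material charged)

| time / min | double product / % | starting material / % |
|---|---|---|
| 1.50 | 3 | 77 |
| 5.00 | 8 | 50 |
| 8.00 | 17 | 38 |
| 12.0 | 18 | 28 |
| 20.0 | 21 | 27 |
| 25.0 | 23 | 24 |
| 30.0 | 23 | 24 |

(standard deviation of a reading: 1.5 percentage points)

- amber: at 30 min take out 90% of the by-product then present, then wait 1.0 h
- grey: at 30 min raise the temperature by 25 K, then wait 1.0 h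
- teal: change nothing and wait 1.0 h more
- red: at 30 min add reagent, 50.0% of the amount charged, then wait 1.0 h

- the volume of additions can be left aside
- a reading or a percentage of double product counts all its forms, free or not
- the earlier runs do not show what temperature does; that part of a forecast is a guess

1. double product, in percent of the starting material first charged, at 30 min
2. which option adds most double product ("none" when 2 percentage points or less is all one gets) (amber / grey / teal / red / none)
3. double product present, in percent of the starting material first charged, after grey
4. double product present, in percent of the starting material first charged, after teal

I build the flask up step by step, counting in percent of the starting material charged. With the first step alone, the loss of starting material leaves 29.0% of reagent, yet the curve flattens. So I add the second step. The gap in the balance, 53.0%, I call mono adduct, and each double product costs a second reagent. That leaves 6.00% of reagent, less than the 24% of starting material read, so reagent is the limiting reagent.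

Dividing one rate by the other cancels [reagent]. On the clock ln([starting material] charged / [starting material] left), which reads 1.43 at the end, double product grows as the selectivity factor times [mono adduct]. I replace that curve by its mean. The reading at 5.00 min stands near mid-clock with a gap of 42.0%, so Simpson's rule gives a mean of 36.8%, and the factor reads 0.438. A straight line would give 0.607, but the gap stands higher than that line at mid-clock. The scatter moves the factor by 0.0285.

The rest follows from the second-step share, the fraction of a further unit of reagent that makes double product: 0.491. I then reckon teal at 25.9%. Amber and grey add no reagent, so I give them the same reagent left, and the effect of temperature stays a guess. I reckon red at 51.7%, though that asks the first step for 29.8% against 24% present, so the share must climb and this figure is low.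

The forecast says 23% now, red as best, 26% after grey and 25% after teal, holding that “the stall is mainly reagent exhaustion”, and its teal stands below mine.

The flask gives 24.4% at 30 min, with 25.1% after teal and 25.0% after grey. The best option is red, which adds 28 percentage points, against 0.75 points for amber.

    starting material + reagent → mono adduct + by-product (k = 0.280 /M/min, Ea = 53.0 kJ/mol)
    reagent + mono adduct → double product + by-product (k = 0.140 /M/min, Ea = 49.0 kJ/mol)
    reagent + double product → triple product + by-product (k = 0.0250 /M/min, Ea = 59.0 kJ/mol)
    reagent + triple product → tetra adduct + by-product (k = 1.40 /M/min, Ea = 59.0 kJ/mol)
    crystals ⇌ double product, rate k5*(cs5 - [double product]) while solid is left; crystals form when [double product] > cs5 (solubility = 0.170 M, k = 11.0 /min)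
    (constants at −20 °C)

The flask keeps 1.62% of its own reagent charge at 30 min, which is 1.70% of the starting material charged, not my 6.00%. The share turns that into 0.83 points, against 0.75 points for teal. The neighbouring flask has 1.80 equiv of reagent and keeps 7.00% of its own charge, so it consumes 64.1% more than this flask, counted on the starting material charged. The share then gives 55.9% double product. The neighbouring flask holds double product of 58.4% at 30 min.

(The numbers in the tables are calculated with made-up constants; the scatter is artificial.)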